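**Retrosynthetic overview**

1. The target is unmasked last: fluoride removes three silyl groups and the freed cyclobutanol opens by retro-aldol to the 1,5-diketone; just before, SmI2 removes a sulfonyl group.
2. The side chain is attached by acyl substitution of a tricyclic δ-lactone with an (E)-allyl sulfone carbanion; the alkoxide set free closes the epoxide on a neighbouring tertiary chloride, with retention.
3. The tricycle comes from a [2+2] photocycloaddition of a (6S)-4-silyloxy-5,6-dihydropyran-2-one with 1,2-dimethylcyclopentene. This one step makes the bond from ring carbon C2 to its acyl carbon, the C1–CH2 bond and both quaternary centres.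
4. Enabling feature: the 1,5-diketone O=C–C2–C1–CH2–C=O spans the cis-dimethylated C1–C2 bond of the cyclopentane, so C1 and C2 are the two carbons of a symmetric alkene. The oxygen-bearing carbon β to the C2 acyl group lets the enol be locked in a chiral six-membered lactone.
5. Ring order: δ-lactone (temporary), cyclobutane on the purchased cyclopentene (temporary), epoxide as the lactone opens, then cleavage of the cyclobutane. Building blocks: a dioxinone and methacrolein; 2-allyl-6-methylphenol.

Key step: step 6

Assumption: the antipode of the binaphthyl Schiff-base ligand in step 2 is the one that sends the dienol ether to the Si face of methacrolein, giving the (S)-carbinol; the sense is to be checked on 5 by Mosher ester analysis before going on.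

**Route**

Step 1
Reactants: 1 2,2,6-trimethyl-4H-1,3-dioxin-4-one
Product: 2 [(2,2-dimethyl-6-methylidene-6H-1,3-dioxin-4-yl)oxy]trimethylsilane
Conditions: LiN(iPr)2 (1.1 equiv), THF, −78 °C; Me3SiCl, −78 °C → rt; distillation
Reagents that add atoms: chlorotrimethylsilane, C[Si](C)(C)Cl
Why: Kinetic deprotonation of the vinylogous ester at the 6-methyl group and O-silylation of the dienolate should give the cross-conjugated silyl dienol ether (silyl ketene acetal formation), with no stereocentre involved.

Step 2
Reactants: 2 silyl dienol ether; 3 methacrolein (2-methylprop-2-enal)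
Product: 5 6-[(2S)-2-hydroxy-3-methylbut-3-en-1-yl]-2,2-dimethyl-4H-1,3-dioxin-4-one, via trimethylsilyl ether 4 (not isolated)
Conditions: Ti(OiPr)4 (5 mol %), Schiff base of 2-amino-2'-hydroxy-1,1'-binaphthyl and 3-bromo-5-tert-butylsalicylaldehyde (5 mol %), 3,5-di-tert-butylsalicylic acid (5 mol %), Et2O, 0 °C; then CF3CO2H, THF–H2O, 0 °C
Reagents that add atoms: none
Why: In this catalytic enantioselective vinylogous Mukaiyama aldol addition the chiral titanium complex activates the aldehyde and the dienol ether attacks through its terminal carbon on the Si face of the C=O group, which sets the (S)-carbinol that later becomes the epoxide carbon.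

Step 3
Reactants: 5 dioxinone aldol adduct
Product: 7 (6S)-6-(prop-1-en-2-yl)oxane-2,4-dione, via acylketene 6 (not isolated)
Conditions: toluene (0.02 M), 110 °C
Reagents that add atoms: none
Why: Thermal retro-[4+2] cleavage of the dioxinone expels acetone, and the acylketene is trapped by the δ-hydroxyl group in a six-membered lactonisation that leaves the carbinol centre untouched.

Step 4
Reactants: 7 isopropenyl keto lactone
Product: 8 (6S)-6-(2-chloropropan-2-yl)oxane-2,4-dione
Conditions: HCl (4 M in dioxane, excess), CH2Cl2, 0 °C → rt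
Reagents that add atoms: hydrogen chloride, Cl
Why: Markovnikov hydrochlorination through the tertiary cation masks the alkene, which would otherwise undergo an intramolecular crossed cycloaddition in step 6, and installs the tertiary leaving group for the later epoxide closure without touching C6.

Step 5
Reactants: 8 chloro keto lactone
Product: 9 (6S)-6-(2-chloropropan-2-yl)-4-(triethylsilyloxy)-5,6-dihydro-2H-pyran-2-one
Conditions: Et3SiCl (1.2 equiv), Et3N (1.5 equiv), CH2Cl2, 0 °C; rapid filtration through Et3N-deactivated silica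
Reagents that add atoms: chlorotriethylsilane, CC[Si](Cl)(CC)CC
Why: O-Silylation of the acidic cyclic β-keto lactone at the ketone oxygen should give the conjugated 4-silyloxy enoate, the locked enol needed for a de Mayo-type cycloaddition.

Step 6
Reactants: 9 silyloxy dihydropyranone; 10 1,2-dimethylcyclopentene
Product: 11 (1S,2R,6R,7R,10S)-10-(2-chloropropan-2-yl)-2,6-dimethyl-1-(triethylsilyloxy)-9-oxatricyclo[5.4.0.0^2,6]undecan-8-one (cis-anti-cis)
Conditions: hν (254 nm, quartz), 10 (10 equiv), MeCN (0.02 M, degassed), 0 °C; chromatography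
Reagents that add atoms: none
Why: Excitation of the β-silyloxy enoate of 9 and intersystem crossing give a triplet that adds to the electron-rich tetrasubstituted alkene 10 through a 1,4-biradical, which closes after spin inversion (enone–alkene [2+2] photocycloaddition, the first half of a de Mayo sequence). The chromophore is the β-oxy-α,β-unsaturated δ-lactone that also reacts in the photocycloadditions of 1,3-dioxin-4-ones and tetronates with simple alkenes. One ring is closed, the cyclobutane, by radical recombination to a four-membered ring cis-fused to the lactone and to the cyclopentane; its bond from the former enol carbon is the acyl–C2 bond of the target and its bond from the former α-carbon is the C1–CH2 bond. The two new quaternary centres (C2 and C6 of 11) should come out cis because both bonds form on one face of the cyclic alkene, while C1 and C7 follow from the cis ring fusion and are cleared in step 15. The absolute sense rests on C10: the alkene should add to the lactone face anti to the pseudo-equatorial 2-chloropropan-2-yl group with its trimethylene bridge turned away from the lactone ring, which leads to (2R,6R), and the other diastereomers are rigid tricycles that chromatography should remove. The step needs cross-addition over dimerisation of 9, secured by the excess of 10, and face and orientation selectivity, secured by the C10 substituent; regioselectivity is no issue because 10 is symmetric.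

Step 7
Reactants: 12 2-allyl-6-methylphenol
Product: 13 2-allyl-6-methylcyclohexa-2,5-diene-1,4-dione
Conditions: O2 (1 atm), Co(salen) [N,N'-bis(salicylidene)ethylenediamine complex of divalent cobalt, C16H14CoN2O2] (5 mol %), MeCN, rt
Reagents that add atoms: dioxygen, O=O
Why: Cobalt-catalysed aerobic oxidation of a 2,6-disubstituted phenol goes through the phenoxyl radical to the para-quinone, the para position being the only free activated site.

Step 8
Reactants: 13 allyl methyl benzoquinone
Product: 14 2-allyl-6-methylbenzene-1,4-diol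
Conditions: Na2S2O4 (excess), EtOAc–H2O, rt, argon
Reagents that add atoms: none
Why: Dithionite reduction of a quinone to the hydroquinone is fast and leaves the allyl group alone.

Step 9
Reactants: 14 hydroquinone
Product: 15 1-allyl-2,5-bis(tert-butyldimethylsilyloxy)-3-methylbenzene
Conditions: tBuMe2SiCl (2.5 equiv), imidazole (5 equiv), DMF, rt → 40 °C
Reagents that add atoms: tert-butyl(chloro)dimethylsilane, CC(C)(C)[Si](C)(C)Cl
Why: Imidazole-mediated silylation protects both phenols, the hindered one included, as fluoride-labile ethers that stand up to organolithium, SmI2 and metathesis conditions.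

Step 10
Reactants: 15 allyl arene; 3 methacrolein
Product: 16 (2E)-4-[2,5-bis(tert-butyldimethylsilyloxy)-3-methylphenyl]-2-methylbut-2-enal
Conditions: 3 (5 equiv), second-generation Hoveyda–Grubbs catalyst RuCl2(H2IMes)(=CH-C6H4-2-OiPr) (5 mol %), CH2Cl2, 40 °C
Reagents that add atoms: none
Why: Olefin cross metathesis of a terminal alkene with an α-substituted acrolein should give the trisubstituted enal as the E isomer under thermodynamic control, which sets the alkene geometry of the target.

Step 11
Reactants: 16 enal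
Product: 17 (2E)-4-[2,5-bis(tert-butyldimethylsilyloxy)-3-methylphenyl]-2-methylbut-2-en-1-ol
Conditions: iBu2AlH (1.2 equiv), CH2Cl2, −78 °C; aq KNaC4H4O6
Reagents that add atoms: none
Why: 1,2-Reduction of the enal by the aluminium hydride gives the allylic alcohol without touching the alkene or the aryl silyl ethers.

Step 12
Reactants: 17 allylic alcohol
Product: 19 [(2E)-4-[2,5-bis(tert-butyldimethylsilyloxy)-3-methylphenyl]-2-methylbut-2-en-1-yl] phenyl sulfone, via allylic mesylate 18 (not isolated)
Conditions: MeSO2Cl, Et3N, THF, 0 °C; then PhSO2Na, DMF, rt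
Reagents that add atoms: sodium benzenesulfinate, [Na+].[O-]S(=O)c1ccccc1
Why: SN2 displacement of the primary allylic mesylate by the sulfur atom of the sulfinate gives the allyl sulfone and keeps the E geometry set in step 10.

Step 13
Reactants: 11 tricyclic lactone; 19 allyl sulfone
Product: 22 (3E)-5-[2,5-bis(tert-butyldimethylsilyloxy)-3-methylphenyl]-1-[(1R,5R,6S,7R)-6-{[(2S)-3,3-dimethyloxiran-2-yl]methyl}-1,5-dimethyl-6-(triethylsilyloxy)bicyclo[3.2.0]heptan-7-yl]-3-methyl-2-(phenylsulfonyl)pent-3-en-1-one (both epimers at the sulfonyl carbon), via lithiated sulfone 20 (not isolated), via dilithium chlorohydrin alkoxide 21 (not isolated)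
Conditions: 19 (2.2 equiv), n-BuLi (2.1 equiv), THF, −78 °C; add 11, −78 → 0 °C, then rt; aq NH4Cl (surplus 19 recovered)
Reagents that add atoms: none
Why: Claisen-type acylation of the α-sulfonyl carbanion by the lactone gives the β-keto sulfone, held as its enolate by the second equivalent of 20 so that no second addition occurs, while the alkoxide set free closes the epoxide by displacing the neighbouring tertiary chloride (chlorohydrin closure) with retention at the carbinol carbon, whose C–O bond is never broken.

Step 14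
Reactants: 22 epoxy β-keto sulfone
Product: 23 (3E)-5-[2,5-bis(tert-butyldimethylsilyloxy)-3-methylphenyl]-1-[(1R,5R,6S,7R)-6-{[(2S)-3,3-dimethyloxiran-2-yl]methyl}-1,5-dimethyl-6-(triethylsilyloxy)bicyclo[3.2.0]heptan-7-yl]-3-methylpent-3-en-1-one
Conditions: SmI2 (3 equiv), THF–MeOH, −78 °C
Reagents that add atoms: none
Why: Reductive desulfonylation of the β-keto sulfone by SmI2 gives a samarium enolate whose kinetic protonation at the α-carbon should leave the alkene in the β,γ-position and E, while the second carbonyl group is still masked in the cyclobutane.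

Step 15
Reactants: 23 silyloxycyclobutane ketone
Product: 25 (4E)-6-(2,5-dihydroxy-3-methylphenyl)-1-[(1R,2R)-2-{[(2S)-3,3-dimethyloxiran-2-yl]acetyl}-1,2-dimethylcyclopentyl]-4-methylhex-4-en-2-one, via cyclobutanol 24 (not isolated)
Conditions: Bu4NF (4 equiv), AcOH (4 equiv), THF, 0 °C → rt, argon; pH 7 buffer
Reagents that add atoms: none
Why: Fluoride cleaves the two aryl silyl ethers and the tertiary triethylsilyl ether, and the cyclobutanol 24, a β-hydroxy ketone in a strained ring, should open by retro-aldol cleavage of its C6–C7 bond (de Mayo fragmentation) to the 1,5-diketone without touching a stereocentre.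

**Compound list**

1 | 2,2,6-trimethyl-4H-1,3-dioxin-4-one | CC1=CC(=O)OC(C)(C)O1 | starting material
2 | [(2,2-dimethyl-6-methylidene-6H-1,3-dioxin-4-yl)oxy]trimethylsilane | C=C1C=C(O[Si](C)(C)C)OC(C)(C)O1 | intermediate
3 | methacrolein (2-methylprop-2-enal) | C=C(C)C=O | starting material
4 | 2,2-dimethyl-6-[(2S)-3-methyl-2-(trimethylsilyloxy)but-3-en-1-yl]-4H-1,3-dioxin-4-one | CC1(C)OC(=O)C=C(C[C@H](O[Si](C)(C)C)C(C)=C)O1 | intermediate
5 | 6-[(2S)-2-hydroxy-3-methylbut-3-en-1-yl]-2,2-dimethyl-4H-1,3-dioxin-4-one | CC1(C)OC(=O)C=C(C[C@H](O)C(C)=C)O1 | intermediate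
6 | (5S)-5-hydroxy-6-methyl-3-oxohepta-1,6-dien-1-one (acylketene) | O=C=CC(=O)C[C@H](O)C(C)=C | intermediate
7 | (6S)-6-(prop-1-en-2-yl)oxane-2,4-dione | O=C1O[C@H](C(C)=C)CC(=O)C1 | intermediate
8 | (6S)-6-(2-chloropropan-2-yl)oxane-2,4-dione | O=C1O[C@H](C(C)(C)Cl)CC(=O)C1 | intermediate
9 | (6S)-6-(2-chloropropan-2-yl)-4-(triethylsilyloxy)-5,6-dihydro-2H-pyran-2-one | O=C1O[C@H](C(C)(C)Cl)CC(O[Si](CC)(CC)CC)=C1 | intermediate
10 | 1,2-dimethylcyclopentene | CC1=C(C)CCC1 | starting material
11 | (1S,2R,6R,7R,10S)-10-(2-chloropropan-2-yl)-2,6-dimethyl-1-(triethylsilyloxy)-9-oxatricyclo[5.4.0.0^2,6]undecan-8-one | O=C1O[C@H](C(C)(C)Cl)C[C@]2(O[Si](CC)(CC)CC)[C@H]1[C@@]1(C)CCC[C@@]21C | intermediate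
12 | 2-allyl-6-methylphenol | C=CCc1cccc(C)c1O | starting material
13 | 2-allyl-6-methylcyclohexa-2,5-diene-1,4-dione | C=CCC1=CC(=O)C=C(C)C1=O | intermediate
14 | 2-allyl-6-methylbenzene-1,4-diol | C=CCc1cc(O)cc(C)c1O | intermediate
15 | 1-allyl-2,5-bis(tert-butyldimethylsilyloxy)-3-methylbenzene | C=CCc1cc(O[Si](C)(C)C(C)(C)C)cc(C)c1O[Si](C)(C)C(C)(C)C | intermediate
16 | (2E)-4-[2,5-bis(tert-butyldimethylsilyloxy)-3-methylphenyl]-2-methylbut-2-enal | C/C(=C\Cc1cc(O[Si](C)(C)C(C)(C)C)cc(C)c1O[Si](C)(C)C(C)(C)C)C=O | intermediate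
17 | (2E)-4-[2,5-bis(tert-butyldimethylsilyloxy)-3-methylphenyl]-2-methylbut-2-en-1-ol | C/C(=C\Cc1cc(O[Si](C)(C)C(C)(C)C)cc(C)c1O[Si](C)(C)C(C)(C)C)CO | intermediate
18 | (2E)-4-[2,5-bis(tert-butyldimethylsilyloxy)-3-methylphenyl]-2-methylbut-2-en-1-yl methanesulfonate | C/C(=C\Cc1cc(O[Si](C)(C)C(C)(C)C)cc(C)c1O[Si](C)(C)C(C)(C)C)COS(C)(=O)=O | intermediate
19 | [(2E)-4-[2,5-bis(tert-butyldimethylsilyloxy)-3-methylphenyl]-2-methylbut-2-en-1-yl] phenyl sulfone | C/C(=C\Cc1cc(O[Si](C)(C)C(C)(C)C)cc(C)c1O[Si](C)(C)C(C)(C)C)CS(=O)(=O)c1ccccc1 | intermediate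
20 | α-lithio derivative of sulfone 19 | C/C(=C\Cc1cc(O[Si](C)(C)C(C)(C)C)cc(C)c1O[Si](C)(C)C(C)(C)C)C([Li])S(=O)(=O)c1ccccc1 | intermediate
21 | dilithium salt (enolate and secondary alkoxide) of the ring-opened chlorohydrin β-keto sulfone, bicyclo[3.2.0]heptane core as in 22 | C/C(=C\Cc1cc(O[Si](C)(C)C(C)(C)C)cc(C)c1O[Si](C)(C)C(C)(C)C)C(S(=O)(=O)c1ccccc1)=C(O[Li])[C@@H]1[C@@]2(C)CCC[C@@]2(C)[C@]1(O[Si](CC)(CC)CC)C[C@H](O[Li])C(C)(C)Cl | intermediate
22 | (3E)-5-[2,5-bis(tert-butyldimethylsilyloxy)-3-methylphenyl]-1-[(1R,5R,6S,7R)-6-{[(2S)-3,3-dimethyloxiran-2-yl]methyl}-1,5-dimethyl-6-(triethylsilyloxy)bicyclo[3.2.0]heptan-7-yl]-3-methyl-2-(phenylsulfonyl)pent-3-en-1-one (epimers at C2 of the pentenone) | C/C(=C\Cc1cc(O[Si](C)(C)C(C)(C)C)cc(C)c1O[Si](C)(C)C(C)(C)C)C(S(=O)(=O)c1ccccc1)C(=O)[C@@H]1[C@@]2(C)CCC[C@@]2(C)[C@]1(O[Si](CC)(CC)CC)C[C@@H]1OC1(C)C | intermediate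
23 | (3E)-5-[2,5-bis(tert-butyldimethylsilyloxy)-3-methylphenyl]-1-[(1R,5R,6S,7R)-6-{[(2S)-3,3-dimethyloxiran-2-yl]methyl}-1,5-dimethyl-6-(triethylsilyloxy)bicyclo[3.2.0]heptan-7-yl]-3-methylpent-3-en-1-one | C/C(=C\Cc1cc(O[Si](C)(C)C(C)(C)C)cc(C)c1O[Si](C)(C)C(C)(C)C)CC(=O)[C@@H]1[C@@]2(C)CCC[C@@]2(C)[C@]1(O[Si](CC)(CC)CC)C[C@@H]1OC1(C)C | intermediate
24 | (3E)-5-(2,5-dihydroxy-3-methylphenyl)-1-[(1R,5R,6S,7R)-6-{[(2S)-3,3-dimethyloxiran-2-yl]methyl}-6-hydroxy-1,5-dimethylbicyclo[3.2.0]heptan-7-yl]-3-methylpent-3-en-1-one | C/C(=C\Cc1cc(O)cc(C)c1O)CC(=O)[C@@H]1[C@@]2(C)CCC[C@@]2(C)[C@]1(O)C[C@@H]1OC1(C)C | intermediate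
25 | (4E)-6-(2,5-dihydroxy-3-methylphenyl)-1-[(1R,2R)-2-{[(2S)-3,3-dimethyloxiran-2-yl]acetyl}-1,2-dimethylcyclopentyl]-4-methylhex-4-en-2-one | C/C(=C\Cc1cc(O)cc(C)c1O)CC(=O)C[C@@]1(C)CCC[C@@]1(C)C(=O)C[C@@H]1OC1(C)C | target

**Step count and risks**

Total step count: 15. Longest linear sequence: 9 steps (steps 1–6 then 13–15; the arene branch, steps 7–12 then 13–15, is equally long).

Steps most likely to fail:

Step 6. The first bond-forming event may discriminate poorly between the lactone faces or between the two orientations of the alkene, so that the (2S,6S) series takes a large share. Photodimerisation of the enoate or hydrogen abstraction from the allylic positions of the alkene may also outrun cycloaddition. The fallback gives up the chiral lactone as enol lock and uses the well-tried 1,3-dioxin-4-one chromophore, and it sets out from 5. HCl in dioxane/CH2Cl2 adds to the isopropenyl group of 5 to give the chlorohydrin dioxinone F1. Irradiation of F1 at 300 nm with excess 10 gives the dioxanone photoadduct as two ring diastereomers; there is no internal bias here, so the carbinol centre serves only as a handle for chromatographic separation, and the cis-anti-cis isomer with the ring carbons as in 11 is the dioxanone photoadduct F2. Treatment of F2 with 20 (3.3 equiv, THF, −78 °C → rt) transfers the acyl group, expels acetone and closes the epoxide; on aqueous work-up the freed cyclobutanol opens by retro-aldol to the diketo sulfone F3. SmI2 in THF–MeOH at −78 °C then gives the bis-silyl ether F4, and Bu4NF/AcOH comes back to the route at 25.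

Step 13. The bulky sulfonyl carbanion may fail to add to the lactone carbonyl, whose α-carbon carries two quaternary neighbours, so that proton transfer or migration of the triethylsilyl group to the freed alkoxide takes over. The fallback replaces the lactone by an aldehyde as the electrophile and sets out from 11. Reduction with iBu2AlH (CH2Cl2, −78 °C) gives the lactol F5. With 20 (3 equiv) the lactol opens to its hydroxy aldehyde form, the alkoxide closes the epoxide, and the carbanion adds to the aldehyde to give the β-hydroxy sulfone F6. Oxidation with Dess–Martin periodinane (NaHCO3, CH2Cl2) comes back to the route at 22.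

Step 15. Cleavage of the crowded tertiary silyl ether may be slow, so that the freed β,γ-epoxy ketone and 1,5-diketone stay long in a fluoride medium (epoxide opening by β-elimination, intramolecular aldol addition, migration of the alkene) while the free hydroquinone is exposed to air oxidation. The fallback changes the order of unmasking and sets out from 22. Bu4NF/AcOH is applied at the β-keto sulfone stage, where the acidic C–H group buffers the medium, and desilylation with retro-aldol opening gives the diketo sulfone hydroquinone F7. SmI2 in THF–MeOH at −78 °C then removes the sulfonyl group as the last step under neutral reducing conditions and comes back to the route at 25.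

**Further compounds**

F1 | step 6 | 6-[(2S)-3-chloro-2-hydroxy-3-methylbutyl]-2,2-dimethyl-4H-1,3-dioxin-4-one | CC1(C)OC(=O)C=C(C[C@H](O)C(C)(C)Cl)O1
F2 | step 6 | 7-[(2S)-3-chloro-2-hydroxy-3-methylbutyl]-2,6,9,9-tetramethyl-8,10-dioxatricyclo[5.4.0.0^2,6]undecan-11-one (cis-anti-cis, ring carbons as in 11) | CC1(C)OC(=O)[C@@H]2[C@@]3(C)CCC[C@@]3(C)[C@]2(C[C@H](O)C(C)(C)Cl)O1
F3 | step 6 | (4E)-6-[2,5-bis(tert-butyldimethylsilyloxy)-3-methylphenyl]-1-[(1R,2R)-2-{[(2S)-3,3-dimethyloxiran-2-yl]acetyl}-1,2-dimethylcyclopentyl]-4-methyl-3-(phenylsulfonyl)hex-4-en-2-one | C/C(=C\Cc1cc(O[Si](C)(C)C(C)(C)C)cc(C)c1O[Si](C)(C)C(C)(C)C)C(S(=O)(=O)c1ccccc1)C(=O)C[C@@]1(C)CCC[C@@]1(C)C(=O)C[C@@H]1OC1(C)C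
F4 | step 6 | (4E)-6-[2,5-bis(tert-butyldimethylsilyloxy)-3-methylphenyl]-1-[(1R,2R)-2-{[(2S)-3,3-dimethyloxiran-2-yl]acetyl}-1,2-dimethylcyclopentyl]-4-methylhex-4-en-2-one | C/C(=C\Cc1cc(O[Si](C)(C)C(C)(C)C)cc(C)c1O[Si](C)(C)C(C)(C)C)CC(=O)C[C@@]1(C)CCC[C@@]1(C)C(=O)C[C@@H]1OC1(C)C
F5 | step 13 | (1S,2R,6R,7R,10S)-10-(2-chloropropan-2-yl)-2,6-dimethyl-1-(triethylsilyloxy)-9-oxatricyclo[5.4.0.0^2,6]undecan-8-ol (both anomers) | OC1O[C@H](C(C)(C)Cl)C[C@]2(O[Si](CC)(CC)CC)[C@H]1[C@@]1(C)CCC[C@@]21C
F6 | step 13 | (3E)-5-[2,5-bis(tert-butyldimethylsilyloxy)-3-methylphenyl]-1-[(1R,5R,6S,7S)-6-{[(2S)-3,3-dimethyloxiran-2-yl]methyl}-1,5-dimethyl-6-(triethylsilyloxy)bicyclo[3.2.0]heptan-7-yl]-3-methyl-2-(phenylsulfonyl)pent-3-en-1-ol (stereoisomer mixture at C1 and C2) | C/C(=C\Cc1cc(O[Si](C)(C)C(C)(C)C)cc(C)c1O[Si](C)(C)C(C)(C)C)C(S(=O)(=O)c1ccccc1)C(O)[C@@H]1[C@@]2(C)CCC[C@@]2(C)[C@]1(O[Si](CC)(CC)CC)C[C@@H]1OC1(C)C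
F7 | step 15 | (4E)-6-(2,5-dihydroxy-3-methylphenyl)-1-[(1R,2R)-2-{[(2S)-3,3-dimethyloxiran-2-yl]acetyl}-1,2-dimethylcyclopentyl]-4-methyl-3-(phenylsulfonyl)hex-4-en-2-one | C/C(=C\Cc1cc(O)cc(C)c1O)C(S(=O)(=O)c1ccccc1)C(=O)C[C@@]1(C)CCC[C@@]1(C)C(=O)C[C@@H]1OC1(C)C
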